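**Remarks on the chemistry**

- Reading the stereodescriptors of the target gives ring B as (2S,3S) but rings A and C as the mirror-image (2R,3R) series, so the (S)-flavanone serves ring B only; racemic naringenin is therefore carried to the triflate and both enantiomers are separated and used there.
- Benzyl ethers stand where methyl ethers could have stood (skeleton, bonds and configuration of the key step unchanged), because a tenfold Lewis-acid demethylation at room temperature would meet a stilbene that can cyclise onto C5B and three acid-labile benzylic ethers.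
- The rings are joined in the order C, B, A, so that no aryl triflate has to survive a nickel-catalysed coupling: each block acts first as arylzinc (ester intact) and only then as redox-active ester.

## Structural features

The target is a trimer of three trans-2-(4-hydroxyphenyl)-6-hydroxy-2,3-dihydrobenzofurans. Central ring B is bonded through its sp3 carbon C3B to the arene carbon C4A of ring A and through its arene carbon C4B to the sp3 carbon C3C of ring C; ring A carries a 3,5-dihydroxyphenyl group on C3A and ring C an (E)-3,4-dihydroxystyryl arm on C4C. The six stereocentres form three vicinal pairs (C2/C3 of each ring), all trans; ring B is (2S,3S), rings A and C are (2R,3R). Fragile elements are the ten phenols (one catechol), the electron-rich stilbene next to the nucleophilic carbon C5B (acid-induced cyclisation), the three benzylic C2–O bonds para to an oxygen substituent (opening under strong acid or as phenoxides), and the C3–H bonds beta to a ring oxygen that can leave. The real difficulty lies in the two inter-ring C(sp3)–C(sp2) bonds C3B–C4A and C3C–C4B, each peri to a substituted neighbour, and in fixing each C3 relative to its C2. The key step exploits that every ring is a contracted naringenin: C2 with its 4-hydroxyphenyl group is flavanone C2, C3a is C4a, the C6–OH is the 7-OH, C4 bears the former 5-OH, and the former carbonyl carbon is the exocyclic carbon on C3. A 1,2-shift of C4a from C4 to C3 therefore delivers the ring with C2 inherited, an electrophile handle (ester) on C3 and a nucleophile handle (triflate) on C4.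

## Logic of the disconnections

**27 to 26.** The ten O–H bonds are traced back to ten O–CH2Ph bonds. Free phenols tolerate neither the organozinc nor the radical steps, and one common group allows a single final operation. The demand is a cleavage without hydrogen (stilbene) and without warm strong acid, which the choice of benzyl meets.

**26 to 21 and 22.** The C3A–aryl bond to the 3,5-dioxygenated phenyl ring is cut. This is the smallest and only symmetrical aryl group, and cutting it last lets ring A enter as the same block as ring C. The forward step must decarboxylate a congested secondary benzylic acid and form the new bond trans to the C2A aryl group.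

**21 (through 20) to 17 and 9.** The C3B–C4A bond is cut between a carboxyl-bearing sp3 carbon and a triflate-bearing arene carbon. The trimer falls into dimer 17 and monomer 9. The forward step needs an arylzinc made from 9 with its ester intact and capture of the C3B radical anti to the C2B aryl group.

**17 (through 16) to 13 and 7.** The C3C–C4B bond is cut in the same way. The dimer falls into the two enantiomeric series, 13 from the (R) line and 7 from the (S) line. The demand is the same pair of handles, used here in the opposite sense on ring B (arene nucleophile).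

**13 to 12 and 11; 11 to 10.** The C4C–alkenyl bond is cut, then the C=C bond of the arm. The triflate of 12 is the natural electrophile and a boronate of fixed E geometry removes any regiochemical question. The coupling has to run without epimerising or opening the ring at C3, which is why it is placed on the carboxylate.

**12 and 9 to 5; 7 to 4.** The C3–C3a bond of each dihydrofuran is cut and C4 is put back into the ring, which is the ring-contraction retron. One step then makes the ring, the trans pair and both handles, with C2 taken from the flavanone. The forward step must favour shift of C4a over shift of the C2 aryl group and must not touch C2.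

**4 and 5 to 3, 2 and 1.** The enantiomers are traced to racemate 3, the O–S bond to 2, and the two O–benzyl bonds to 1. Both enantiomers are needed (one part of 4, two of 5), and separation after the last base-mediated step makes any base-induced racemisation irrelevant. The demand is selective alkylation of the two non-chelated phenols.

## Other disconnections considered

**Alternative 1:** The cut removes the C3A–C3aA bond and the C2A–aryl bond of ring A and leaves O1A–C7aA for a later C–O ring closure. In the forward sense 4-methoxyphenyllithium A4 adds to the (E)-styryl pinacol boronate A3; a palladium catalyst with a chiral ferrocenyl bisphosphine then delivers the aryl group of triflate A2 to the alkene carbon remote from boron while the anisyl group shifts from boron to carbon, giving boronate A1.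
- In its favour: both stereocentres of ring A arise in one catalytic, reagent-controlled step from achiral parts, and anti addition across the E alkene maps onto the trans relation after closure. On absolute stereocontrol without a resolution it is the better of the two plans.
- Against it here: a beta-aryl alkenyl boronate with a pinacol ligand is prone to direct transmetalation instead of the metallate shift. A2 is flanked by an ester and a chlorine. A1 is a secondary benzylic boronate open to protodeboronation. The ring must still be closed by C–O coupling onto a hindered aryl chloride, and the ester on C4A must still be turned into the hard C3B–C4A bond.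
- Comparison: structurally it solves one ring of three, whereas the chosen plan draws all three rings from one flavanone. Mechanistically it is a polar 1,2-metallate shift against a cationoid 1,2-aryl shift, both stereospecific. In step economy the chosen plan is ahead, since ring A alone would cost about as many steps as the whole monomer block.

**Alternative 2:** The cut removes the three C2–aryl bonds at once. In the forward sense the tris-acid A6 loses three CO2 under an iridium photocatalyst and a nickel bipyridine catalyst, and each C2 radical couples with 4-bromoanisole A7 to give trimer A5.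
- In its favour: alpha-oxy acids are ideal substrates for this coupling, no activation step is needed, and one operation installs three identical groups. On step economy for the C2 aryl groups and on freedom from preformed organometallics it is the better.
- Against it here: stereochemical information must flow from C3 to C2, so three triaryl-substituted C3 centres of two opposite series and both congested inter-ring bonds have to be built first, without the C2 aryl groups to steer them. The hard part is moved upstream, not removed. Three couplings in one flask multiply incomplete conversion and diastereomer formation, and the C4C ester of A5 still needs several steps to become the styryl arm.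
- Comparison: structurally the chosen plan relays C2 to C3 from a resolved flavanone, the alternative relays C3 to C2. Mechanistically both rely on a radical captured by nickel anti to a neighbouring substituent and are equal on that point. In overall step count the chosen plan is expected to be shorter.

**Alternative 3:** The cut takes apart the benzene ring of ring A (C7aA–C7A, C5A–C6A, C3aA–C7aA). In the forward sense cyclobutenone A9 is heated with ethoxyacetylene A10; ring opening to a vinylketene, [2+2] addition, a second ring opening and 6π closure give phenol A8.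
- In its favour: the most hindered bond, C3B–C4A, never has to be made by coupling because the arene grows from a substituent already on C3B. No metal is involved, and the two oxygens come out differentiated. On making that bond it is the better of the two plans.
- Against it here: A9 must first be built on C3B over several steps, and the aryl triflate has to survive prolonged heating. A8 then needs the whole dihydrofuran of ring A built onto C3aA, the most hindered of three activated positions, with two new stereocentres set by reagent control relative to a remote ring B. The ethyl ether adds a second protecting group type.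
- Comparison: structurally the chosen plan brings ring A in whole and stereodefined. Mechanistically a pericyclic cascade stands against a radical cross-coupling, and the alternative is the safer on sterics at C3B. In step economy the chosen plan is clearly shorter.

Key step: step 4

## Route

**Step 1**
Reactants: 1 (±)-naringenin
Product: 2 rac-7-(benzyloxy)-2-[4-(benzyloxy)phenyl]-5-hydroxychroman-4-one
Conditions: BnBr (2.2 equiv), K2CO3, acetone, reflux
Reagents that add atoms: benzyl bromide, BrCc1ccccc1
Why: Williamson etherification; the 7-OH and 4'-OH are the acidic, free phenols, while the 5-OH is locked in a hydrogen bond to the carbonyl and stays untouched. Any ring opening to the chalcone under base is harmless because the material is racemic.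

**Step 2**
Reactants: 2 rac-4',7-di-O-benzylnaringenin
Product: 3 rac-7-(benzyloxy)-2-[4-(benzyloxy)phenyl]-4-oxochroman-5-yl trifluoromethanesulfonate
Conditions: Tf2O, pyridine, CH2Cl2, 0 °C
Reagents that add atoms: trifluoromethanesulfonic anhydride, O=S(=O)(OS(=O)(=O)C(F)(F)F)C(F)(F)F
Why: O-sulfonylation of the only remaining phenol; the strong electrophile overcomes the chelation of the 5-OH at low temperature, well before the ketone can be enolised.

**Step 3**
Reactants: 3 rac-triflate
Product: 4 (2S)-enantiomer of 3; 5 (2R)-enantiomer of 3 (collected as separate fractions)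
Conditions: preparative SFC on an amylose tris(3,5-dimethylphenylcarbamate) phase, CO2/MeOH, 35 °C
Reagents that add atoms: none
Why: Chromatographic enantiomer separation on a polysaccharide phase, routine for flavanones; it is placed after the last base-mediated step so that the configuration at C2 is fixed for good. The absolute configuration is assigned by comparison with a sample made from (S)-naringenin; 4 feeds ring B and 5 feeds rings A and C.

**Step 4**
Reactants: 4 (2S)-7-(benzyloxy)-2-[4-(benzyloxy)phenyl]-4-oxochroman-5-yl trifluoromethanesulfonate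
Product: 7 methyl (2S,3S)-6-(benzyloxy)-2-[4-(benzyloxy)phenyl]-4-{[(trifluoromethyl)sulfonyl]oxy}-2,3-dihydro-1-benzofuran-3-carboxylate, via enol ether 6 (not isolated)
Conditions: HC(OMe)3, H2SO4 (0.5 equiv), rt; then PhI(OAc)2 (1.2 equiv), rt
Reagents that add atoms: trimethyl orthoformate, COC(OC)OC
Why: Acid and the orthoformate turn the C4 ketone into enol ether 6; the electrophilic iodane adds at C3 anti to the C2 aryl group and methanol closes C4 to a dimethyl ketal, so that the phenyl-λ3-iodanyl group sits equatorial and trans to the aryl group. Loss of iodobenzene then drives a 1,2-shift of the arene carbon C4a from C4 to C3 through a phenonium-like bridged transition state, and the dimethoxycarbenium ion left at C4 gives up one methyl group to become the exocyclic methyl ester. The closest known reaction type is the oxidative ring contraction of flavanones and chromanones by hypervalent iodine or Tl(NO3)3 in trimethyl orthoformate, a relative of the oxidative 1,2-aryl shift of aryl ketones to arylacetic esters. The dihydrofuran of ring B is thus formed by ring contraction (extrusion of C4 from the pyranone), not by a cyclisation, and the one new skeletal bond is C3B–C3aB. The new stereocentre C3B is set by the stereospecific shift: C4a enters C3 with inversion, opposite to the departing iodane, which places the ester trans to the C2 aryl group, and this is also the more stable epimer; C2 is not involved under acid, so (2S) is carried over. The step needs ring contraction to win over the shift of the C2 aryl group (isoflavone), over dehydrogenation (flavone) and over plain alpha-methoxylation. The substrate secures this through the C4 ketal, whose two oxygen atoms push the shift and whose axial methoxy group keeps the C2 aryl group equatorial, so that the ring bond C4–C4a and not the C2–aryl bond lies antiperiplanar to the C3–I bond. The para benzyloxy group and the ortho ring oxygen keep C4a a good migrating carbon in spite of the ortho triflate.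

**Step 5**
Reactants: 5 (2R)-enantiomer of 4
Product: 9 methyl (2R,3R)-6-(benzyloxy)-2-[4-(benzyloxy)phenyl]-4-{[(trifluoromethyl)sulfonyl]oxy}-2,3-dihydro-1-benzofuran-3-carboxylate, via enol ether 8 (not isolated)
Conditions: HC(OMe)3, H2SO4 (0.5 equiv), rt; then PhI(OAc)2 (1.2 equiv), rt
Reagents that add atoms: trimethyl orthoformate, COC(OC)OC
Why: The same oxidative ring contraction by 1,2-aryl shift as in step 4, run on the mirror-image flavanone; it gives the trans (2R,3R) block for rings A and C with C2 retained.

**Step 6**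
Reactants: 10 3,4-bis(benzyloxy)benzaldehyde
Product: 11 2-{(E)-2-[3,4-bis(benzyloxy)phenyl]ethenyl}-4,4,5,5-tetramethyl-1,3,2-dioxaborolane
Conditions: CH2(Bpin)2, lithium 2,2,6,6-tetramethylpiperidide (LiTMP), THF, 0 °C; then 10, −78 °C to rt
Reagents that add atoms: bis(4,4,5,5-tetramethyl-1,3,2-dioxaborolan-2-yl)methane, CC1(C)OB(CB2OC(C)(C)C(C)(C)O2)OC1(C)C
Why: Boron–Wittig olefination; the lithiated geminal bis(boronate) adds to the aldehyde and syn B–O elimination from the less hindered adduct gives the E alkenyl boronate.

**Step 7**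
Reactants: 9 (2R,3R) ester triflate
Product: 12 (2R,3R)-6-(benzyloxy)-2-[4-(benzyloxy)phenyl]-4-{[(trifluoromethyl)sulfonyl]oxy}-2,3-dihydro-1-benzofuran-3-carboxylic acid
Conditions: Me3SnOH, 1,2-dichloroethane, 80 °C; dilute HCl work-up
Reagents that add atoms: trimethyltin hydroxide, C[Sn](C)(C)O
Why: Tin hydroxide hydrolysis of a methyl ester under essentially neutral conditions; it avoids the enolate that would expel the ring oxygen (retro-oxa-Michael opening) and leaves the aryl triflate alone.

**Step 8**
Reactants: 12 (2R,3R) acid triflate; 11 (E)-alkenyl boronate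
Product: 13 (2R,3R)-6-(benzyloxy)-2-[4-(benzyloxy)phenyl]-4-{(E)-2-[3,4-bis(benzyloxy)phenyl]ethenyl}-2,3-dihydro-1-benzofuran-3-carboxylic acid
Conditions: Pd(dppf)Cl2 (5 mol %), K3PO4, 1,4-dioxane/H2O, 70 °C; then dilute HCl
Reagents that add atoms: none
Why: Suzuki–Miyaura coupling of an aryl triflate with an alkenyl boronate, with retention of the E geometry and no regiochemical ambiguity. It is run on the carboxylate, whose negative charge protects C3–H from deprotonation, so neither epimerisation nor ring opening is expected.

**Step 9**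
Reactants: 13 ring C acid; 7 (2S,3S) ester triflate (2.5 equiv)
Product: 16 methyl (2S,3S)-6-(benzyloxy)-2-[4-(benzyloxy)phenyl]-4-[(2R,3R)-6-(benzyloxy)-2-[4-(benzyloxy)phenyl]-4-{(E)-2-[3,4-bis(benzyloxy)phenyl]ethenyl}-2,3-dihydro-1-benzofuran-3-yl]-2,3-dihydro-1-benzofuran-3-carboxylate, via N-acyloxyphthalimide 14 (not isolated), via arylzinc triflate 15 (not isolated)
Conditions: 13, N-hydroxyphthalimide, DIC, CH2Cl2, rt, then evaporation; 7, Zn, NiCl2(dme) (cat.), N,N'-bis(2,6-diisopropylphenyl)ethane-1,2-diimine (cat.), DMF, rt, filtered; both combined with NiCl2·glyme (20 mol %), 4,4'-di-tert-butyl-2,2'-bipyridine (40 mol %), THF/DMF, rt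
Reagents that add atoms: none
Why: Nickel-catalysed zinc insertion into the aryl triflate gives 15 with the ester intact, and base-free carbodiimide activation gives redox-active ester 14; their union is a nickel-catalysed decarboxylative Negishi-type arylation in which 14 is reduced to the C3C radical and the aryl–nickel species captures it. The planar benzylic radical is approached anti to the C2C aryl group, so C3C–C4B forms trans (3R); C2C and both centres of ring B are not involved.

**Step 10**
Reactants: 16 ring B–ring C ester
Product: 17 the carboxylic acid of 16 (CO2H on C3B)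
Conditions: Me3SnOH, 1,2-dichloroethane, 80 °C; dilute HCl work-up
Reagents that add atoms: trimethyltin hydroxide, C[Sn](C)(C)O
Why: The same neutral tin hydroxide hydrolysis as in step 7; stilbene, benzyl ethers and the benzylic ring ethers are inert to it.

**Step 11**
Reactants: 17 ring B–ring C acid; 9 (2R,3R) ester triflate (2.5 equiv)
Product: 20 trimer methyl ester: 16 in which the C3B ester is replaced by the C4A-linked ring A unit methyl (2R,3R)-6-(benzyloxy)-2-[4-(benzyloxy)phenyl]-2,3-dihydro-1-benzofuran-3-carboxylate (ring A 2R,3R; ring B 2S,3S; ring C 2R,3R), via N-acyloxyphthalimide 18 (not isolated), via arylzinc triflate 19 (not isolated)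
Conditions: 17, N-hydroxyphthalimide, DIC, CH2Cl2, rt, then evaporation; 9, Zn, NiCl2(dme) (cat.), N,N'-bis(2,6-diisopropylphenyl)ethane-1,2-diimine (cat.), DMF, rt, filtered; both combined with NiCl2·glyme (20 mol %), 4,4'-di-tert-butyl-2,2'-bipyridine (40 mol %), THF/DMF, rt
Reagents that add atoms: none
Why: The same nickel-catalysed decarboxylative arylation of a redox-active ester with an arylzinc reagent; decarboxylation erases the old C3B centre and capture of the radical anti to the C2B aryl group sets C3B–C4A trans (3S). The cheap monomer is the excess partner and the triflate of ring B has already been consumed, so no competing aryl electrophile is present.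

**Step 12**
Reactants: 20 trimer methyl ester
Product: 21 the carboxylic acid of 20 (CO2H on C3A)
Conditions: Me3SnOH, 1,2-dichloroethane, 80 °C; dilute HCl work-up
Reagents that add atoms: trimethyltin hydroxide, C[Sn](C)(C)O
Why: Neutral tin hydroxide hydrolysis as in steps 7 and 10; the ester is hindered but is a methyl ester, the best case for this reagent.

**Step 13**
Reactants: 21 trimer acid; 22 1,3-bis(benzyloxy)-5-bromobenzene
Product: 26 deca-O-benzyl ether of the target, via N-acyloxyphthalimide 23 (not isolated), via aryllithium 24 (not isolated), via arylzinc chloride 25 (not isolated)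
Conditions: 21, N-hydroxyphthalimide, DIC, CH2Cl2, rt, then evaporation; 22, n-BuLi, THF, −78 °C, then ZnCl2, to rt; both combined with NiCl2·glyme (20 mol %), 4,4'-di-tert-butyl-2,2'-bipyridine (40 mol %), THF/DMF, rt
Reagents that add atoms: none
Why: Bromine–lithium exchange and transmetalation give 25, which enters the same nickel-catalysed decarboxylative arylation; the small, unhindered arylzinc meets the most congested radical. Capture anti to the C2A aryl group sets C3A trans (3R).

**Step 14**
Reactants: 26 deca-O-benzyl ether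
Product: 27 the target, CNP0099535.1
Conditions: BCl3, pentamethylbenzene, CH2Cl2, −78 °C; MeOH quench at −78 °C
Reagents that add atoms: none
Why: Lewis-acid debenzylation with a non-basic cation scavenger; each benzyl group leaves as a cation that the arene traps at −78 °C, while the aryloxyboron species present until the quench are too electron-poor to attack the stilbene or to ionise the benzylic C2–O bonds. Hydrogenolysis is excluded by the stilbene.

## Compound list

1 | (±)-naringenin, rac-5,7-dihydroxy-2-(4-hydroxyphenyl)chroman-4-one | O=C1CC(c2ccc(O)cc2)Oc2cc(O)cc(O)c12 | starting material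
2 | rac-7-(benzyloxy)-2-[4-(benzyloxy)phenyl]-5-hydroxychroman-4-one | O=C1CC(c2ccc(OCc3ccccc3)cc2)Oc2cc(OCc3ccccc3)cc(O)c12 | intermediate
3 | rac-7-(benzyloxy)-2-[4-(benzyloxy)phenyl]-4-oxochroman-5-yl trifluoromethanesulfonate | O=C1CC(c2ccc(OCc3ccccc3)cc2)Oc2cc(OCc3ccccc3)cc(OS(=O)(=O)C(F)(F)F)c12 | intermediate
4 | (2S)-7-(benzyloxy)-2-[4-(benzyloxy)phenyl]-4-oxochroman-5-yl trifluoromethanesulfonate, (S)-4',7-di-O-benzylnaringenin 5-triflate | O=C1C[C@@H](c2ccc(OCc3ccccc3)cc2)Oc2cc(OCc3ccccc3)cc(OS(=O)(=O)C(F)(F)F)c12 | intermediate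
5 | (2R)-7-(benzyloxy)-2-[4-(benzyloxy)phenyl]-4-oxochroman-5-yl trifluoromethanesulfonate | O=C1C[C@H](c2ccc(OCc3ccccc3)cc2)Oc2cc(OCc3ccccc3)cc(OS(=O)(=O)C(F)(F)F)c12 | intermediate
6 | (2S)-7-(benzyloxy)-2-[4-(benzyloxy)phenyl]-4-methoxy-2H-chromen-5-yl trifluoromethanesulfonate (methyl enol ether of 4) | COC1=C[C@@H](c2ccc(OCc3ccccc3)cc2)Oc2cc(OCc3ccccc3)cc(OS(=O)(=O)C(F)(F)F)c12 | intermediate (not isolated)
7 | methyl (2S,3S)-6-(benzyloxy)-2-[4-(benzyloxy)phenyl]-4-{[(trifluoromethyl)sulfonyl]oxy}-2,3-dihydro-1-benzofuran-3-carboxylate (trans; ring B block) | c7ccccc7COc1ccc([C@H]2Oc3cc(OCc7ccccc7)cc(OS(=O)(=O)C(F)(F)F)c3[C@@H]2C(=O)OC)cc1 | intermediate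
8 | (2R)-7-(benzyloxy)-2-[4-(benzyloxy)phenyl]-4-methoxy-2H-chromen-5-yl trifluoromethanesulfonate (methyl enol ether of 5) | COC1=C[C@H](c2ccc(OCc3ccccc3)cc2)Oc2cc(OCc3ccccc3)cc(OS(=O)(=O)C(F)(F)F)c12 | intermediate (not isolated)
9 | methyl (2R,3R)-6-(benzyloxy)-2-[4-(benzyloxy)phenyl]-4-{[(trifluoromethyl)sulfonyl]oxy}-2,3-dihydro-1-benzofuran-3-carboxylate (trans; block for rings A and C) | c7ccccc7COc1ccc([C@@H]2Oc3cc(OCc7ccccc7)cc(OS(=O)(=O)C(F)(F)F)c3[C@H]2C(=O)OC)cc1 | intermediate
10 | 3,4-bis(benzyloxy)benzaldehyde | O=Cc1ccc(OCc2ccccc2)c(OCc2ccccc2)c1 | starting material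
11 | 2-{(E)-2-[3,4-bis(benzyloxy)phenyl]ethenyl}-4,4,5,5-tetramethyl-1,3,2-dioxaborolane | CC1(C)OB(/C=C/c2ccc(OCc3ccccc3)c(OCc3ccccc3)c2)OC1(C)C | intermediate
12 | (2R,3R)-6-(benzyloxy)-2-[4-(benzyloxy)phenyl]-4-{[(trifluoromethyl)sulfonyl]oxy}-2,3-dihydro-1-benzofuran-3-carboxylic acid | c7ccccc7COc1ccc([C@@H]2Oc3cc(OCc7ccccc7)cc(OS(=O)(=O)C(F)(F)F)c3[C@H]2C(=O)O)cc1 | intermediate
13 | (2R,3R)-6-(benzyloxy)-2-[4-(benzyloxy)phenyl]-4-{(E)-2-[3,4-bis(benzyloxy)phenyl]ethenyl}-2,3-dihydro-1-benzofuran-3-carboxylic acid (ring C acid) | c7ccccc7COc1ccc([C@@H]2Oc3cc(OCc7ccccc7)cc(/C=C/c4ccc(OCc7ccccc7)c(OCc7ccccc7)c4)c3[C@H]2C(=O)O)cc1 | intermediate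
14 | 1,3-dioxoisoindolin-2-yl ester of 13 (N-acyloxyphthalimide) | c7ccccc7COc1ccc([C@@H]2Oc3cc(OCc7ccccc7)cc(/C=C/c4ccc(OCc7ccccc7)c(OCc7ccccc7)c4)c3[C@H]2C(=O)ON2C(=O)c3ccccc3C2=O)cc1 | intermediate (not isolated)
15 | {(2S,3S)-6-(benzyloxy)-2-[4-(benzyloxy)phenyl]-3-(methoxycarbonyl)-2,3-dihydro-1-benzofuran-4-yl}zinc trifluoromethanesulfonate | c7ccccc7COc1ccc([C@H]2Oc3cc(OCc7ccccc7)cc([Zn]OS(=O)(=O)C(F)(F)F)c3[C@@H]2C(=O)OC)cc1 | intermediate (not isolated)
16 | ring B–ring C dimer: methyl (2S,3S)-6-(benzyloxy)-2-[4-(benzyloxy)phenyl]-4-[(2R,3R)-6-(benzyloxy)-2-[4-(benzyloxy)phenyl]-4-{(E)-2-[3,4-bis(benzyloxy)phenyl]ethenyl}-2,3-dihydro-1-benzofuran-3-yl]-2,3-dihydro-1-benzofuran-3-carboxylate | O(Cc7ccccc7)c1ccc([C@H]2Oc3cc(OCc7ccccc7)cc([C@@H]4c5c(/C=C/c6ccc(OCc7ccccc7)c(OCc7ccccc7)c6)cc(OCc7ccccc7)cc5O[C@H]4c4ccc(OCc7ccccc7)cc4)c3[C@@H]2C(=O)OC)cc1 | intermediate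
17 | carboxylic acid of 16 (CO2H on C3B; ring B 2S,3S; ring C 2R,3R) | O(Cc7ccccc7)c1ccc([C@H]2Oc3cc(OCc7ccccc7)cc([C@@H]4c5c(/C=C/c6ccc(OCc7ccccc7)c(OCc7ccccc7)c6)cc(OCc7ccccc7)cc5O[C@H]4c4ccc(OCc7ccccc7)cc4)c3[C@@H]2C(=O)O)cc1 | intermediate
18 | 1,3-dioxoisoindolin-2-yl ester of 17 | O(Cc7ccccc7)c1ccc([C@H]2Oc3cc(OCc7ccccc7)cc([C@@H]4c5c(/C=C/c6ccc(OCc7ccccc7)c(OCc7ccccc7)c6)cc(OCc7ccccc7)cc5O[C@H]4c4ccc(OCc7ccccc7)cc4)c3[C@@H]2C(=O)ON2C(=O)c3ccccc3C2=O)cc1 | intermediate (not isolated)
19 | {(2R,3R)-6-(benzyloxy)-2-[4-(benzyloxy)phenyl]-3-(methoxycarbonyl)-2,3-dihydro-1-benzofuran-4-yl}zinc trifluoromethanesulfonate | c7ccccc7COc1ccc([C@@H]2Oc3cc(OCc7ccccc7)cc([Zn]OS(=O)(=O)C(F)(F)F)c3[C@H]2C(=O)OC)cc1 | intermediate (not isolated)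
20 | trimer methyl ester: ring A (2R,3R, CO2Me on C3A) bonded through C4A to C3B of ring B (2S,3S), ring B bonded through C4B to C3C of ring C (2R,3R, styryl arm on C4C); eight benzyl ethers | O(Cc7ccccc7)c1ccc([C@H]2Oc3cc(OCc7ccccc7)cc([C@@H]4c5c(/C=C/c6ccc(OCc7ccccc7)c(OCc7ccccc7)c6)cc(OCc7ccccc7)cc5O[C@H]4c4ccc(OCc7ccccc7)cc4)c3[C@@H]2c2cc(OCc7ccccc7)cc3c2[C@@H](C(=O)OC)[C@H](c2ccc(OCc7ccccc7)cc2)O3)cc1 | intermediate
21 | carboxylic acid of 20 (CO2H on C3A) | O(Cc7ccccc7)c1ccc([C@H]2Oc3cc(OCc7ccccc7)cc([C@@H]4c5c(/C=C/c6ccc(OCc7ccccc7)c(OCc7ccccc7)c6)cc(OCc7ccccc7)cc5O[C@H]4c4ccc(OCc7ccccc7)cc4)c3[C@@H]2c2cc(OCc7ccccc7)cc3c2[C@@H](C(=O)O)[C@H](c2ccc(OCc7ccccc7)cc2)O3)cc1 | intermediate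
22 | 1,3-bis(benzyloxy)-5-bromobenzene | Brc1cc(OCc2ccccc2)cc(OCc2ccccc2)c1 | starting material
23 | 1,3-dioxoisoindolin-2-yl ester of 21 | O(Cc7ccccc7)c1ccc([C@H]2Oc3cc(OCc7ccccc7)cc([C@@H]4c5c(/C=C/c6ccc(OCc7ccccc7)c(OCc7ccccc7)c6)cc(OCc7ccccc7)cc5O[C@H]4c4ccc(OCc7ccccc7)cc4)c3[C@@H]2c2cc(OCc7ccccc7)cc3c2[C@@H](C(=O)ON2C(=O)c4ccccc4C2=O)[C@H](c2ccc(OCc7ccccc7)cc2)O3)cc1 | intermediate (not isolated)
24 | [3,5-bis(benzyloxy)phenyl]lithium | [Li]c1cc(OCc2ccccc2)cc(OCc2ccccc2)c1 | intermediate (not isolated)
25 | [3,5-bis(benzyloxy)phenyl]zinc chloride | Cl[Zn]c1cc(OCc2ccccc2)cc(OCc2ccccc2)c1 | intermediate (not isolated)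
26 | deca-O-benzyl ether of the target (ring A 2R,3R; ring B 2S,3S; ring C 2R,3R; E stilbene) | O(Cc7ccccc7)c1ccc([C@H]2Oc3cc(OCc7ccccc7)cc([C@@H]4c5c(/C=C/c6ccc(OCc7ccccc7)c(OCc7ccccc7)c6)cc(OCc7ccccc7)cc5O[C@H]4c4ccc(OCc7ccccc7)cc4)c3[C@@H]2c2cc(OCc7ccccc7)cc3c2[C@@H](c2cc(OCc7ccccc7)cc(OCc7ccccc7)c2)[C@H](c2ccc(OCc7ccccc7)cc2)O3)cc1 | intermediate
27 | CNP0099535.1 (ring A 2R,3R; ring B 2S,3S; ring C 2R,3R) | Oc1ccc([C@H]2Oc3cc(O)cc([C@@H]4c5c(/C=C/c6ccc(O)c(O)c6)cc(O)cc5O[C@H]4c4ccc(O)cc4)c3[C@@H]2c2cc(O)cc3c2[C@@H](c2cc(O)cc(O)c2)[C@H](c2ccc(O)cc2)O3)cc1 | target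

## Step count and least certain steps

Total step count: 14. Longest linear sequence: 12 steps (1, 2, 3, 5, 7, 8, 9, 10, 11, 12, 13, 14).

**Step 4 (key step; step 5 shares the risk).** Most likely failure is diversion of the iodane intermediate into a shift of the electron-rich C2 aryl group or into dehydrogenation, because the ortho triflate lowers the migratory aptitude of C4a and may slow ketal formation at the peri position. Electrophilic attack of the activated iodane on a benzyloxyarene is a second possible loss. Fallback, from 4 back to 7: acylation of the lithium enolate of 4 (LiN(SiMe3)2, CF3CO2CH2CF3, THF, −78 °C) gives the 3-(trifluoroacetyl)flavanone F1. Diazo transfer with loss of the trifluoroacetyl group (MsN3, Et3N, MeCN) gives the 3-diazochromanone F2. Irradiation in methanol then brings about a Wolff rearrangement, in which only the carbonyl-bound arene carbon C4a can migrate to C3; the ketene is trapped as 7 together with its cis epimer F3, and NaOMe in MeOH at 0 °C converges both on 7.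

**Step 9.** Zinc insertion next to the ortho ring junction may be slow and give way to reductive homocoupling. In the coupling, beta-hydride or beta-aryloxy elimination from a C3–nickel species would lead to aromatisation or ring opening instead of reductive elimination. Fallback, from 7 back to 16: halide exchange of the triflate ([Cp*Ru(MeCN)3]OTf, NaI, 1,3-dimethyl-2-imidazolidinone, 100 °C) gives the aryl iodide F4. F4 is joined to 14 by nickel-catalysed reductive cross-electrophile coupling (NiBr2(dme), 4,4'-di-tert-butyl-2,2'-bipyridine, Zn, DMA), so that no organozinc reagent has to be prepared.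

**Step 11.** The C3B radical is peri to the whole ring C unit, so capture by the aryl–nickel species may be slow. Hydrogen abstraction, dimerisation or seven-membered cyclisation of the radical onto the stilbene would then compete. Fallback, from 7 and 9 back to 20: the order of the two unions at ring B is inverted. 7 is hydrolysed (Me3SnOH) to the acid F5 and activated (N-hydroxyphthalimide, DIC) to the N-acyloxyphthalimide F6. Coupling with 19 forms C3B–C4A while the C3B radical is still unhindered and gives the ring A–ring B ester triflate F7. Zinc insertion as in step 9 gives the arylzinc F8, which is coupled with 14 to reach 20.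

**Step 13.** The C3A radical is formed in the most crowded position of the molecule, and decarboxylative reduction may outrun arylation. Fallback, from 12 back to 26: the aryl group is put on ring A before the rings are joined. 12 is activated to the N-acyloxyphthalimide F9 and coupled with 25 to give the ring A triflate F10. Zinc insertion gives the arylzinc F11, which is coupled with 18 to give 26 directly, at the price of an aryl triflate that must survive one nickel-catalysed coupling.

**Step 14.** Cation-driven side reactions are the danger: cyclisation of the stilbene onto C5B if free acid builds up, C-benzylation of the electron-rich rings, and air oxidation of the decaphenol during isolation. Fallback, from 26 back to 27: push–pull cleavage with AlCl3 and N,N-dimethylaniline (CH2Cl2, 0 °C), in which the amine takes up the benzyl groups and buffers the acid, is followed directly by peracetylation (Ac2O, pyridine) to the decaacetate F12. F12 is purified and then deacetylated under near-neutral conditions (NH4OAc, aqueous MeOH) to 27.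

## Further compounds

F1 | step 4 | (2S)-7-(benzyloxy)-2-[4-(benzyloxy)phenyl]-4-oxo-3-(trifluoroacetyl)chroman-5-yl trifluoromethanesulfonate (C3 enolised) | O=C1C(C(=O)C(F)(F)F)[C@@H](c2ccc(OCc3ccccc3)cc2)Oc2cc(OCc3ccccc3)cc(OS(=O)(=O)C(F)(F)F)c12
F2 | step 4 | (2R)-7-(benzyloxy)-2-[4-(benzyloxy)phenyl]-3-diazo-4-oxochroman-5-yl trifluoromethanesulfonate (same spatial arrangement at C2 as in 4; the descriptor changes with the priorities) | O=C1C(=[N+]=[N-])[C@@H](c2ccc(OCc3ccccc3)cc2)Oc2cc(OCc3ccccc3)cc(OS(=O)(=O)C(F)(F)F)c12
F3 | step 4 | methyl (2S,3R)-6-(benzyloxy)-2-[4-(benzyloxy)phenyl]-4-{[(trifluoromethyl)sulfonyl]oxy}-2,3-dihydro-1-benzofuran-3-carboxylate (cis epimer of 7) | c7ccccc7COc1ccc([C@H]2Oc3cc(OCc7ccccc7)cc(OS(=O)(=O)C(F)(F)F)c3[C@H]2C(=O)OC)cc1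
F4 | step 9 | methyl (2S,3S)-6-(benzyloxy)-2-[4-(benzyloxy)phenyl]-4-iodo-2,3-dihydro-1-benzofuran-3-carboxylate | c7ccccc7COc1ccc([C@H]2Oc3cc(OCc7ccccc7)cc(I)c3[C@@H]2C(=O)OC)cc1
F5 | step 11 | (2S,3S)-6-(benzyloxy)-2-[4-(benzyloxy)phenyl]-4-{[(trifluoromethyl)sulfonyl]oxy}-2,3-dihydro-1-benzofuran-3-carboxylic acid | c7ccccc7COc1ccc([C@H]2Oc3cc(OCc7ccccc7)cc(OS(=O)(=O)C(F)(F)F)c3[C@@H]2C(=O)O)cc1
F6 | step 11 | 1,3-dioxoisoindolin-2-yl ester of F5 | c7ccccc7COc1ccc([C@H]2Oc3cc(OCc7ccccc7)cc(OS(=O)(=O)C(F)(F)F)c3[C@@H]2C(=O)ON2C(=O)c3ccccc3C2=O)cc1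
F7 | step 11 | ring A–ring B dimer: methyl (2R,3R)-6-(benzyloxy)-2-[4-(benzyloxy)phenyl]-4-[(2S,3S)-6-(benzyloxy)-2-[4-(benzyloxy)phenyl]-4-{[(trifluoromethyl)sulfonyl]oxy}-2,3-dihydro-1-benzofuran-3-yl]-2,3-dihydro-1-benzofuran-3-carboxylate | O(Cc7ccccc7)c1ccc([C@H]2Oc3cc(OCc7ccccc7)cc(OS(=O)(=O)C(F)(F)F)c3[C@@H]2c2cc(OCc7ccccc7)cc3c2[C@@H](C(=O)OC)[C@H](c2ccc(OCc7ccccc7)cc2)O3)cc1
F8 | step 11 | arylzinc trifluoromethanesulfonate of F7 (zinc on C4B) | O(Cc7ccccc7)c1ccc([C@H]2Oc3cc(OCc7ccccc7)cc([Zn]OS(=O)(=O)C(F)(F)F)c3[C@@H]2c2cc(OCc7ccccc7)cc3c2[C@@H](C(=O)OC)[C@H](c2ccc(OCc7ccccc7)cc2)O3)cc1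
F9 | step 13 | 1,3-dioxoisoindolin-2-yl ester of 12 | c7ccccc7COc1ccc([C@@H]2Oc3cc(OCc7ccccc7)cc(OS(=O)(=O)C(F)(F)F)c3[C@H]2C(=O)ON2C(=O)c3ccccc3C2=O)cc1
F10 | step 13 | (2R,3R)-6-(benzyloxy)-2-[4-(benzyloxy)phenyl]-3-[3,5-bis(benzyloxy)phenyl]-2,3-dihydro-1-benzofuran-4-yl trifluoromethanesulfonate | c7ccccc7COc1ccc([C@@H]2Oc3cc(OCc7ccccc7)cc(OS(=O)(=O)C(F)(F)F)c3[C@H]2c2cc(OCc7ccccc7)cc(OCc7ccccc7)c2)cc1
F11 | step 13 | {(2R,3R)-6-(benzyloxy)-2-[4-(benzyloxy)phenyl]-3-[3,5-bis(benzyloxy)phenyl]-2,3-dihydro-1-benzofuran-4-yl}zinc trifluoromethanesulfonate | c7ccccc7COc1ccc([C@@H]2Oc3cc(OCc7ccccc7)cc([Zn]OS(=O)(=O)C(F)(F)F)c3[C@H]2c2cc(OCc7ccccc7)cc(OCc7ccccc7)c2)cc1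
F12 | step 14 | deca-O-acetate of the target | CC(=O)Oc1ccc([C@H]2Oc3cc(OC(C)=O)cc([C@@H]4c5c(/C=C/c6ccc(OC(C)=O)c(OC(C)=O)c6)cc(OC(C)=O)cc5O[C@H]4c4ccc(OC(C)=O)cc4)c3[C@@H]2c2cc(OC(C)=O)cc3c2[C@@H](c2cc(OC(C)=O)cc(OC(C)=O)c2)[C@H](c2ccc(OC(C)=O)cc2)O3)cc1
A1 | alternative 1 | methyl 3-chloro-2-[1-(3,5-dimethoxyphenyl)-2-(4-methoxyphenyl)-2-(4,4,5,5-tetramethyl-1,3,2-dioxaborolan-2-yl)ethyl]-5-methoxybenzoate (C2A and C3A as in the target) | COC(=O)c1cc(OC)cc(Cl)c1[C@@H](c1cc(OC)cc(OC)c1)[C@H](c1ccc(OC)cc1)B1OC(C)(C)C(C)(C)O1
A2 | alternative 1 | methyl 3-chloro-5-methoxy-2-{[(trifluoromethyl)sulfonyl]oxy}benzoate | COC(=O)c1cc(OC)cc(Cl)c1OS(=O)(=O)C(F)(F)F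
A3 | alternative 1 | 2-[(E)-2-(3,5-dimethoxyphenyl)ethenyl]-4,4,5,5-tetramethyl-1,3,2-dioxaborolane | COc1cc(/C=C/B2OC(C)(C)C(C)(C)O2)cc(OC)c1
A4 | alternative 1 | (4-methoxyphenyl)lithium | [Li]c1ccc(OC)cc1
A5 | alternative 2 | permethylated trimer with a methyl ester on C4C and all six stereocentres | COc1ccc([C@H]2Oc3cc(OC)cc([C@@H]4c5c(C(=O)OC)cc(OC)cc5O[C@H]4c4ccc(OC)cc4)c3[C@@H]2c2cc(OC)cc3c2[C@@H](c2cc(OC)cc(OC)c2)[C@H](c2ccc(OC)cc2)O3)cc1
A6 | alternative 2 | tris(2,3-dihydrobenzofuran-2-carboxylic acid) precursor of A5 (drawn all-trans; the C2 configuration is lost in the step) | OC(=O)[C@H]2Oc3cc(OC)cc([C@@H]4c5c(C(=O)OC)cc(OC)cc5O[C@H]4C(=O)O)c3[C@@H]2c2cc(OC)cc3c2[C@@H](c2cc(OC)cc(OC)c2)[C@H](C(=O)O)O3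
A7 | alternative 2 | 4-bromoanisole | COc1ccc(Br)cc1
A8 | alternative 3 | (2S,3S)-3-(3-ethoxy-5-hydroxyphenyl)-6-methoxy-2-(4-methoxyphenyl)-2,3-dihydro-1-benzofuran-4-yl trifluoromethanesulfonate | COc1ccc([C@H]2Oc3cc(OC)cc(OS(=O)(=O)C(F)(F)F)c3[C@@H]2c2cc(O)cc(OCC)c2)cc1
A9 | alternative 3 | 6-methoxy-2-(4-methoxyphenyl)-3-(3-oxocyclobut-1-en-1-yl)-2,3-dihydro-1-benzofuran-4-yl trifluoromethanesulfonate (trans, ring B configuration) | COc1ccc([C@H]2Oc3cc(OC)cc(OS(=O)(=O)C(F)(F)F)c3[C@@H]2C2=CC(=O)C2)cc1
A10 | alternative 3 | ethoxyacetylene | CCOC#C
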